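**Plan**

- Retrosynthetic cuts: first the 8-O-acetyl group and the benzyl ethers, then the C8–O bond (hydroxylation para to the 5-hydroxyl), then O1–C2 and C3–O of ring C (back to a 2'-hydroxychalcone), then the ring A bond C4a–C8a, then the ketone–CH2 bond to a 2-pyrone, and last the cinnamoyl C=C bond.
- Enabling feature: ring A carries oxygens on C5, C7 and C8a in a 1,3,5 pattern and the acyl carbon C4 on C4a. It is an acylphloroglucinol whose 7-methoxy group can be carried as the enol ether of a 3,5,7-triketo ester masked as a 4-methoxy-2-pyrone.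
- Forward order: the ring B aldehyde is extended to a cinnamoyl Weinreb amide, the pyrone methyl anion is C-acylated with it, pyrone opening and Claisen folding close ring A (chalcone), oxidative cyclisation closes ring C, and the C8 oxygen, the acetate and debenzylation follow.
- Stereochemistry: the target has no stereocentre. The only stereo-element on the way is the E double bond from the Horner–Wadsworth–Emmons step, and it is consumed when ring C forms.

Key step: step 3

Remark on the chemistry: compounds 9, F7 and F8 are racemic trans compounds, and each SMILES shows one enantiomer. The two hydroxyls of chalcone 7 are equivalent, so its mono-protection gives a single compound.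

**Route**

Step 1
Reactants: 1 3,4-bis(benzyloxy)benzaldehyde; 2 diethyl {2-[methoxy(methyl)amino]-2-oxoethyl}phosphonate
Product: 3 (2E)-3-[3,4-bis(benzyloxy)phenyl]-N-methoxy-N-methylprop-2-enamide
Conditions: NaH, THF, 0 °C to rt
Reagents that add atoms: none
Why: Horner–Wadsworth–Emmons olefination of an aromatic aldehyde with the sodium anion of a stabilised amide phosphonate should give the E-acrylamide and delivers the acyl donor directly as a Weinreb amide.

Step 2
Reactants: 4 4-methoxy-6-methyl-2H-pyran-2-one; 3 (2E)-3-[3,4-bis(benzyloxy)phenyl]-N-methoxy-N-methylprop-2-enamide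
Product: 5 6-{(3E)-4-[3,4-bis(benzyloxy)phenyl]-2-oxobut-3-en-1-yl}-4-methoxy-2H-pyran-2-one
Conditions: 4 (1.5 equiv), LiN(iPr)2 (1.5 equiv), THF, −78 °C; then 3, −78 to −30 °C; aq NH4Cl
Reagents that add atoms: none
Why: C-acylation of a lithium dienolate by a Weinreb amide: LiN(iPr)2 deprotonates the C6 methyl of the pyrone (a vinylogous ester), the anion adds 1,2 to the amide carbonyl, and the chelated tetrahedral adduct persists until the quench, so over-addition and quenching of the anion by the acidic product are avoided while the amide is a poor Michael acceptor.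

Step 3
Reactants: 5 6-{(3E)-4-[3,4-bis(benzyloxy)phenyl]-2-oxobut-3-en-1-yl}-4-methoxy-2H-pyran-2-one
Product: 7 (2E)-3-[3,4-bis(benzyloxy)phenyl]-1-(2,6-dihydroxy-4-methoxyphenyl)prop-2-en-1-one, via ring-opened keto ester 6 (not isolated)
Conditions: Mg(OMe)2 (3 equiv), MeOH, reflux; then cold 1 M HCl to pH 4
Reagents that add atoms: none
Why: Methoxide adds to the lactone carbonyl of 5 and opens the pyrone to the magnesium chelate of keto ester 6, whose C6 methylene between the two ketones is the most acidic site; its enolate carbon attacks the ester carbonyl, methoxide leaves and the cyclohexenedione enolises to the aromatic ring (a polyketide-type intramolecular Claisen condensation). The closest known reaction type is the biomimetic folding of 3,5,7-triketo esters masked as 4-methoxy-2-pyrones to acylphloroglucinol monomethyl ethers with Mg(OMe)2 or methanolic KOH. Ring A closes in a 6-exo-trig (enolendo) mode on the ester carbonyl, joining the acyl-bearing carbon (later C4a) to the former lactone carbon (later C8a or, equivalently, C5). No stereocentre is created and the E enone is not touched. The step needs Claisen rather than aldol folding: the enol ether at C3 of 6 removes the ketone electrophile of the aldol mode, keeps C2 out of play as a nucleophile, holds the ester and the keto chain cis on the C2=C3 bond and ends as the 7-methoxy group, while magnesium chelation of the 5,7-diketone fixes the carbanion at C6. Because the two new hydroxyls are equivalent, either can later become the ring oxygen O1, so no regiochemical question arises.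

Step 4
Reactants: 7 (2E)-3-[3,4-bis(benzyloxy)phenyl]-1-(2,6-dihydroxy-4-methoxyphenyl)prop-2-en-1-one
Product: 8 (2E)-3-[3,4-bis(benzyloxy)phenyl]-1-[2-hydroxy-4-methoxy-6-(methoxymethoxy)phenyl]prop-2-en-1-one
Conditions: MOMCl (1.1 equiv), iPr2NEt, CH2Cl2, 0 °C
Reagents that add atoms: chloromethyl methyl ether, COCCl
Why: Selective mono-O-alkylation of a 2,6-dihydroxyaryl ketone: only one hydroxyl can be hydrogen-bonded to the carbonyl at a time, the free one is capped, and the remaining one is then locked in the chelate and inert to the weak amine base.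

Step 5
Reactants: 8 (2E)-3-[3,4-bis(benzyloxy)phenyl]-1-[2-hydroxy-4-methoxy-6-(methoxymethoxy)phenyl]prop-2-en-1-one
Product: 10 2-[3,4-bis(benzyloxy)phenyl]-3-hydroxy-7-methoxy-5-(methoxymethoxy)-4H-chromen-4-one, via trans-dihydroflavonol 9 (not isolated)
Conditions: 30% H2O2, 2 M NaOH, MeOH/THF, 0 °C to rt; then dilute HCl
Reagents that add atoms: hydrogen peroxide, OO
Why: Algar–Flynn–Oyamada oxidation: the 2'-phenoxide closes 6-endo onto the enone while alkaline peroxide oxygenates the α-carbon to give dihydroflavonol 9, whose transient trans stereocentres are erased on further oxidation to the flavonol, as is well known for 2'-hydroxy-6'-(methoxymethoxy)chalcones.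

Step 6
Reactants: 10 2-[3,4-bis(benzyloxy)phenyl]-3-hydroxy-7-methoxy-5-(methoxymethoxy)-4H-chromen-4-one
Product: 11 3-(benzyloxy)-2-[3,4-bis(benzyloxy)phenyl]-7-methoxy-5-(methoxymethoxy)-4H-chromen-4-one
Conditions: BnBr, K2CO3, DMF, rt
Reagents that add atoms: benzyl bromide, BrCc1ccccc1
Why: Williamson etherification of the acidic 3-hydroxyl, the only free hydroxyl in 10, masks it for the later acetylation and is removed at the end together with the ring B benzyl ethers.

Step 7
Reactants: 11 3-(benzyloxy)-2-[3,4-bis(benzyloxy)phenyl]-7-methoxy-5-(methoxymethoxy)-4H-chromen-4-one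
Product: 12 3-(benzyloxy)-2-[3,4-bis(benzyloxy)phenyl]-5-hydroxy-7-methoxy-4H-chromen-4-one
Conditions: 3 M HCl, MeOH/THF, 50 °C
Reagents that add atoms: none
Why: Acid-catalysed acetal cleavage (transacetalisation to methanol) removes the MOM group peri to the carbonyl, while benzyl ethers are stable to dilute acid.

Step 8
Reactants: 12 3-(benzyloxy)-2-[3,4-bis(benzyloxy)phenyl]-5-hydroxy-7-methoxy-4H-chromen-4-one
Product: 14 3-(benzyloxy)-2-[3,4-bis(benzyloxy)phenyl]-5,8-dihydroxy-7-methoxy-4H-chromen-4-one, via potassium aryl sulfate 13 (not isolated)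
Conditions: K2S2O8, aq KOH, pyridine, 10–20 °C; acidify and remove unchanged 12; then aq HCl, Na2SO3, 80 °C
Reagents that add atoms: potassium peroxodisulfate, [K+].[K+].[O-]S(=O)(=O)OOS(=O)(=O)[O-]
Why: Elbs persulfate oxidation: the 5-phenoxide attacks a peroxide oxygen of peroxodisulfate through its para carbon C8 to give aryl sulfate 13, which acid hydrolysis converts into the 8-phenol, the classical way from 5-hydroxy-3,7-dialkoxyflavones to gossypetin ethers.

Step 9
Reactants: 14 3-(benzyloxy)-2-[3,4-bis(benzyloxy)phenyl]-5,8-dihydroxy-7-methoxy-4H-chromen-4-one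
Product: 15 3-(benzyloxy)-2-[3,4-bis(benzyloxy)phenyl]-5-hydroxy-7-methoxy-4-oxo-4H-chromen-8-yl acetate
Conditions: Ac2O (1.05 equiv), pyridine, CH2Cl2, 0 °C
Reagents that add atoms: acetic anhydride, CC(=O)OC(C)=O
Why: Chemoselective O-acylation: the 5-hydroxyl is held in a six-membered hydrogen bond to the C4 carbonyl and resists mild acetylation, so one equivalent of anhydride should esterify only the free 8-hydroxyl.

Step 10
Reactants: 15 3-(benzyloxy)-2-[3,4-bis(benzyloxy)phenyl]-5-hydroxy-7-methoxy-4-oxo-4H-chromen-8-yl acetate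
Product: 16 2-(3,4-dihydroxyphenyl)-3,5-dihydroxy-7-methoxy-4-oxo-4H-chromen-8-yl acetate (gossypetin 7-methyl ether 8-acetate)
Conditions: H2 (1 atm), Pd/C, EtOAc/THF, rt
Reagents that add atoms: none
Why: Catalytic hydrogenolysis cleaves the three benzyl ethers under neutral aprotic conditions that leave the aryl acetate and the flavonol C2=C3 bond intact, and the acetate has no neighbouring free hydroxyl to migrate to.

**Compound list**

1 | 3,4-bis(benzyloxy)benzaldehyde | O=Cc1ccc(OCc2ccccc2)c(OCc2ccccc2)c1 | starting material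
2 | diethyl {2-[methoxy(methyl)amino]-2-oxoethyl}phosphonate | CCOP(=O)(OCC)CC(=O)N(C)OC | starting material
3 | (2E)-3-[3,4-bis(benzyloxy)phenyl]-N-methoxy-N-methylprop-2-enamide | CON(C)C(=O)/C=C/c1ccc(OCc2ccccc2)c(OCc2ccccc2)c1 | intermediate
4 | 4-methoxy-6-methyl-2H-pyran-2-one | COC1=CC(=O)OC(C)=C1 | starting material
5 | 6-{(3E)-4-[3,4-bis(benzyloxy)phenyl]-2-oxobut-3-en-1-yl}-4-methoxy-2H-pyran-2-one | COC1=CC(=O)OC(CC(=O)/C=C/c2ccc(OCc3ccccc3)c(OCc3ccccc3)c2)=C1 | intermediate
6 | methyl (2E,8E)-9-[3,4-bis(benzyloxy)phenyl]-3-methoxy-5,7-dioxonona-2,8-dienoate (magnesium enolate in the flask) | COC(=O)/C=C(/OC)CC(=O)CC(=O)/C=C/c1ccc(OCc2ccccc2)c(OCc2ccccc2)c1 | intermediate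
7 | (2E)-3-[3,4-bis(benzyloxy)phenyl]-1-(2,6-dihydroxy-4-methoxyphenyl)prop-2-en-1-one | COc1cc(O)c(C(=O)/C=C/c2ccc(OCc3ccccc3)c(OCc3ccccc3)c2)c(O)c1 | intermediate
8 | (2E)-3-[3,4-bis(benzyloxy)phenyl]-1-[2-hydroxy-4-methoxy-6-(methoxymethoxy)phenyl]prop-2-en-1-one | COCOc1cc(OC)cc(O)c1C(=O)/C=C/c1ccc(OCc2ccccc2)c(OCc2ccccc2)c1 | intermediate
9 | racemic trans-(2R*,3R*)-2-[3,4-bis(benzyloxy)phenyl]-3-hydroxy-7-methoxy-5-(methoxymethoxy)-2,3-dihydro-4H-chromen-4-one | O=C1c2c(OCOC)cc(OC)cc2O[C@H](c2ccc(OCc3ccccc3)c(OCc3ccccc3)c2)[C@H]1O | intermediate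
10 | 2-[3,4-bis(benzyloxy)phenyl]-3-hydroxy-7-methoxy-5-(methoxymethoxy)-4H-chromen-4-one | COCOc1cc(OC)cc2oc(-c3ccc(OCc4ccccc4)c(OCc4ccccc4)c3)c(O)c(=O)c12 | intermediate
11 | 3-(benzyloxy)-2-[3,4-bis(benzyloxy)phenyl]-7-methoxy-5-(methoxymethoxy)-4H-chromen-4-one | COCOc1cc(OC)cc2oc(-c3ccc(OCc4ccccc4)c(OCc4ccccc4)c3)c(OCc3ccccc3)c(=O)c12 | intermediate
12 | 3-(benzyloxy)-2-[3,4-bis(benzyloxy)phenyl]-5-hydroxy-7-methoxy-4H-chromen-4-one | COc1cc(O)c2c(=O)c(OCc3ccccc3)c(-c3ccc(OCc4ccccc4)c(OCc4ccccc4)c3)oc2c1 | intermediate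
13 | potassium 3-(benzyloxy)-2-[3,4-bis(benzyloxy)phenyl]-5-hydroxy-7-methoxy-4-oxo-4H-chromen-8-yl sulfate | COc1cc(O)c2c(=O)c(OCc3ccccc3)c(-c3ccc(OCc4ccccc4)c(OCc4ccccc4)c3)oc2c1OS(=O)(=O)[O-].[K+] | intermediate
14 | 3-(benzyloxy)-2-[3,4-bis(benzyloxy)phenyl]-5,8-dihydroxy-7-methoxy-4H-chromen-4-one | COc1cc(O)c2c(=O)c(OCc3ccccc3)c(-c3ccc(OCc4ccccc4)c(OCc4ccccc4)c3)oc2c1O | intermediate
15 | 3-(benzyloxy)-2-[3,4-bis(benzyloxy)phenyl]-5-hydroxy-7-methoxy-4-oxo-4H-chromen-8-yl acetate | COc1cc(O)c2c(=O)c(OCc3ccccc3)c(-c3ccc(OCc4ccccc4)c(OCc4ccccc4)c3)oc2c1OC(C)=O | intermediate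
16 | 2-(3,4-dihydroxyphenyl)-3,5-dihydroxy-7-methoxy-4-oxo-4H-chromen-8-yl acetate (gossypetin 7-methyl ether 8-acetate) | COc1cc(O)c2c(=O)c(O)c(-c3ccc(O)c(O)c3)oc2c1OC(C)=O | target

**Step count**

Total: 10 steps. Longest linear sequence: 10 steps (1 to 16); pyrone 4 joins at step 2.

**Steps most likely to fail**

Step 8 (Elbs oxidation). The lipophilic phenoxide may dissolve poorly in the aqueous medium, conversion may stay low, the electron-rich ring may be degraded oxidatively, and some attack may occur at C6. The fallback sets out from 12 and comes back at 16.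
- Forcing benzylation of the chelated 5-hydroxyl (BnBr, K2CO3, DMF, 70 °C) should give 3,5-bis(benzyloxy)-2-[3,4-bis(benzyloxy)phenyl]-7-methoxy-4H-chromen-4-one F1.
- Electrophilic iodination (N-iodosuccinimide, catalytic CF3CO2H, MeCN, 0 °C) should go to C8, the position that 5,7-dialkoxyflavones offer once the 5-hydroxyl chelate is gone, giving 3,5-bis(benzyloxy)-2-[3,4-bis(benzyloxy)phenyl]-8-iodo-7-methoxy-4H-chromen-4-one F2.
- Miyaura borylation (bis(pinacolato)diboron, PdCl2(dppf), KOAc, dioxane, 90 °C) should give the pinacol boronate 3,5-bis(benzyloxy)-2-[3,4-bis(benzyloxy)phenyl]-7-methoxy-8-(4,4,5,5-tetramethyl-1,3,2-dioxaborolan-2-yl)-4H-chromen-4-one F3.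
- Oxidation (NaBO3, THF/H2O, rt) should give 3,5-bis(benzyloxy)-2-[3,4-bis(benzyloxy)phenyl]-8-hydroxy-7-methoxy-4H-chromen-4-one F4.
- Acetylation (Ac2O, pyridine, catalytic 4-dimethylaminopyridine) should give 3,5-bis(benzyloxy)-2-[3,4-bis(benzyloxy)phenyl]-7-methoxy-4-oxo-4H-chromen-8-yl acetate F5.
- Hydrogenolysis of the four benzyl ethers (H2, Pd/C, EtOAc/THF) should give target 16.

Step 5 (Algar–Flynn–Oyamada oxidation). The 6'-alkoxy group may divert the cyclisation to the 5-exo path, so that an aurone forms in place of the flavonol. The fallback sets out from 8 and comes back at 12.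
- Capping the chelated hydroxyl as well (NaH, MOMCl, THF, 0 °C) should give (2E)-3-[3,4-bis(benzyloxy)phenyl]-1-[4-methoxy-2,6-bis(methoxymethoxy)phenyl]prop-2-en-1-one F6.
- Weitz–Scheffer epoxidation (30% H2O2, aq NaOH, MeOH/THF), in which no phenoxide is present to cyclise, should give racemic trans-{3-[3,4-bis(benzyloxy)phenyl]oxiran-2-yl}[4-methoxy-2,6-bis(methoxymethoxy)phenyl]methanone F7.
- HCl in MeOH at 55 °C should strip both acetals, and the freed phenol should open the epoxide at the benzylic carbon to give racemic trans-2-[3,4-bis(benzyloxy)phenyl]-3,5-dihydroxy-7-methoxy-2,3-dihydro-4H-chromen-4-one F8.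
- Dehydrogenation (I2, KOAc, AcOH, reflux) should give 2-[3,4-bis(benzyloxy)phenyl]-3,5-dihydroxy-7-methoxy-4H-chromen-4-one F9.
- One equivalent of BnBr (K2CO3, DMF, rt) should alkylate only the unchelated 3-hydroxyl and give 12.

Step 3 (pyrone opening and Claisen folding). Methoxide may add to the enone, the 1,3-diketone may undergo retro-Claisen cleavage, and the product may close to the flavanone by oxa-Michael addition during acidification. The fallback runs the same folding before the enone is present; it sets out from 4 and comes back at 8.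
- Acylation of the lithium anion of 4 with N-methoxy-N-methylacetamide (LiN(iPr)2, THF, −78 °C) should give 4-methoxy-6-(2-oxopropyl)-2H-pyran-2-one F10.
- Mg(OMe)2 in MeOH at reflux should fold it, through the ring-opened ester methyl (2E)-3-methoxy-5,7-dioxooct-2-enoate F11, to 1-(2,6-dihydroxy-4-methoxyphenyl)ethan-1-one F12.
- Mono-protection (MOMCl, iPr2NEt, CH2Cl2, 0 °C) should give 1-[2-hydroxy-4-methoxy-6-(methoxymethoxy)phenyl]ethan-1-one F13.
- Claisen–Schmidt condensation with aldehyde 1 (KOH, EtOH, rt) should give chalcone 8.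

**Further compounds**

F1 | step 8 | 3,5-bis(benzyloxy)-2-[3,4-bis(benzyloxy)phenyl]-7-methoxy-4H-chromen-4-one | COc1cc(OCc2ccccc2)c2c(=O)c(OCc3ccccc3)c(-c3ccc(OCc4ccccc4)c(OCc4ccccc4)c3)oc2c1
F2 | step 8 | 3,5-bis(benzyloxy)-2-[3,4-bis(benzyloxy)phenyl]-8-iodo-7-methoxy-4H-chromen-4-one | COc1cc(OCc2ccccc2)c2c(=O)c(OCc3ccccc3)c(-c3ccc(OCc4ccccc4)c(OCc4ccccc4)c3)oc2c1I
F3 | step 8 | 3,5-bis(benzyloxy)-2-[3,4-bis(benzyloxy)phenyl]-7-methoxy-8-(4,4,5,5-tetramethyl-1,3,2-dioxaborolan-2-yl)-4H-chromen-4-one | COc1cc(OCc2ccccc2)c2c(=O)c(OCc3ccccc3)c(-c3ccc(OCc4ccccc4)c(OCc4ccccc4)c3)oc2c1B1OC(C)(C)C(C)(C)O1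
F4 | step 8 | 3,5-bis(benzyloxy)-2-[3,4-bis(benzyloxy)phenyl]-8-hydroxy-7-methoxy-4H-chromen-4-one | COc1cc(OCc2ccccc2)c2c(=O)c(OCc3ccccc3)c(-c3ccc(OCc4ccccc4)c(OCc4ccccc4)c3)oc2c1O
F5 | step 8 | 3,5-bis(benzyloxy)-2-[3,4-bis(benzyloxy)phenyl]-7-methoxy-4-oxo-4H-chromen-8-yl acetate | COc1cc(OCc2ccccc2)c2c(=O)c(OCc3ccccc3)c(-c3ccc(OCc4ccccc4)c(OCc4ccccc4)c3)oc2c1OC(C)=O
F6 | step 5 | (2E)-3-[3,4-bis(benzyloxy)phenyl]-1-[4-methoxy-2,6-bis(methoxymethoxy)phenyl]prop-2-en-1-one | COCOc1cc(OC)cc(OCOC)c1C(=O)/C=C/c1ccc(OCc2ccccc2)c(OCc2ccccc2)c1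
F7 | step 5 | racemic trans-{3-[3,4-bis(benzyloxy)phenyl]oxiran-2-yl}[4-methoxy-2,6-bis(methoxymethoxy)phenyl]methanone | COCOc1cc(OC)cc(OCOC)c1C(=O)[C@@H]1O[C@H]1c1ccc(OCc2ccccc2)c(OCc2ccccc2)c1
F8 | step 5 | racemic trans-(2R*,3R*)-2-[3,4-bis(benzyloxy)phenyl]-3,5-dihydroxy-7-methoxy-2,3-dihydro-4H-chromen-4-one | O=C1c2c(O)cc(OC)cc2O[C@H](c2ccc(OCc3ccccc3)c(OCc3ccccc3)c2)[C@H]1O
F9 | step 5 | 2-[3,4-bis(benzyloxy)phenyl]-3,5-dihydroxy-7-methoxy-4H-chromen-4-one | COc1cc(O)c2c(=O)c(O)c(-c3ccc(OCc4ccccc4)c(OCc4ccccc4)c3)oc2c1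
F10 | step 3 | 4-methoxy-6-(2-oxopropyl)-2H-pyran-2-one | COC1=CC(=O)OC(CC(C)=O)=C1
F11 | step 3 | methyl (2E)-3-methoxy-5,7-dioxooct-2-enoate | COC(=O)/C=C(/OC)CC(=O)CC(C)=O
F12 | step 3 | 1-(2,6-dihydroxy-4-methoxyphenyl)ethan-1-one | COc1cc(O)c(C(C)=O)c(O)c1
F13 | step 3 | 1-[2-hydroxy-4-methoxy-6-(methoxymethoxy)phenyl]ethan-1-one | COCOc1cc(OC)cc(O)c1C(C)=O
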